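The rings are lettered as follows: F is chlorinated, C is central, B/D sit on C, G/H are their C-linked trioxygenated phenyls, and A/E are terminal. A mirror plane through ring C (C-2, C-5) and ring F makes the biaryl bonds B(C-6)–G(C-1) and D(C-6)–H(C-1) identical. Each ring B/D carbon involved lies between two oxygen-bearing carbons. Both bonds are cut together. One double Suzuki coupling joins two 2,4,6-trimethoxyphenyl units to a symmetric dibromide, the B–C(F)–D tetraaryl ether, which is methyl-protected except for benzyl ethers on the two oxygens reserved for A/E. Every crowded diaryl ether is grown outwards from F by phenol O-alkylation with a bromomethylpyranone, followed by alkoxide-induced isomerisation of the pyranone to a resorcinol.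

Key step: step 11

Remark on the chemistry: rings B and D are numbered from the carbon bearing O–A (or O–E) as C-1, so C-4 bears the oxygen to ring C and C-6 bears G (or H); the target has no stereocentre and no stereogenic axis because G and H are symmetric about their biaryl bonds, and E descriptors occur only in the transient open-chain intermediates, which are drawn in neutral form.

Step 1
Reactants: 1 2-chloro-1,3-dimethoxybenzene
Product: 3 4-chloro-3,5-dimethoxyphenol, via aryl pinacol boronate 2 (not isolated)
Conditions: [Ir(OMe)(cod)]2 (cat.), dtbpy, B2pin2, THF, 80 °C; then KHSO5 (as Oxone), acetone/H2O, rt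
Reagents that add atoms: bis(pinacolato)diboron, CC1(C)OB(OC1(C)C)B1OC(C)(C)C(C)(C)O1 (boryl group of 2); potassium peroxymonosulfate, [K+].[O-]S(=O)(=O)OO (hydroxyl oxygen of 3)
Why: Iridium-catalysed aromatic C–H borylation is governed by sterics and should reach only C-5, the single C–H with no ortho substituent, and oxidation of the C–B bond in the same flask gives the phenol while the aryl chloride stays inert in both stages (one-pot borylation/oxidation).

Step 2
Reactants: 4 4-methoxy-6-methyl-2H-pyran-2-one
Product: 5 6-(bromomethyl)-4-methoxy-2H-pyran-2-one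
Conditions: NBS, AIBN (cat.), PhCF3, reflux
Reagents that add atoms: N-bromosuccinimide, O=C1CCC(=O)N1Br
Why: Wohl–Ziegler bromination of the 6-methyl group through the pyranone-stabilised allylic radical is the established entry to this bromide, and a non-polar medium keeps ionic bromination at C-3 in check.

Step 3
Reactants: 3 4-chloro-3,5-dimethoxyphenol; 5 6-(bromomethyl)-4-methoxy-2H-pyran-2-one
Product: 6 6-[(4-chloro-3,5-dimethoxyphenoxy)methyl]-4-methoxy-2H-pyran-2-one
Conditions: K2CO3, acetone, reflux
Reagents that add atoms: none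
Why: Williamson ether synthesis: the phenoxide displaces a primary allylic-type bromide by SN2, so the oxygen that will end up between two oxygenated carbons of ring C is bonded before that ring exists and no hindered aryl–oxygen coupling is needed.

Step 4
Reactants: 6 6-[(4-chloro-3,5-dimethoxyphenoxy)methyl]-4-methoxy-2H-pyran-2-one
Product: 8 2-(4-chloro-3,5-dimethoxyphenoxy)-5-methoxybenzene-1,3-diol (ring C–F diol), via ring-opened keto ester 7 (not isolated)
Conditions: NaOMe (5 equiv), MeOH, sealed vessel, 65 → 120 °C, Ar; then 1 M HCl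
Reagents that add atoms: sodium methoxide, [Na+].[O-]C (ester methoxy group of 7 only, lost again on ring closure)
Why: Alkoxide-induced isomerisation of a 4-alkoxy-2-pyranone to a 5-alkoxyresorcinol, known for the parent 4 itself (which gives 5-methoxyresorcinol): methoxide opens the lactone to 7, the ketone enolate at the ArO–CH2 carbon closes onto the ester (intramolecular Claisen condensation), and tautomerisation to the aromatic bis-phenoxide makes the sequence irreversible, while the aryloxy group raises the acidity of the reacting CH2 and methoxide matches the 4-methoxy group so that exchange at C-4 is degenerate.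

Step 5
Reactants: 9 4-hydroxy-6-methyl-2H-pyran-2-one
Product: 10 4-(benzyloxy)-6-methyl-2H-pyran-2-one
Conditions: BnBr, K2CO3, DMF, rt → 50 °C
Reagents that add atoms: benzyl bromide, BrCc1ccccc1
Why: O-Alkylation of the vinylogous carboxylic acid at O-4 under Williamson conditions in a polar aprotic solvent is the usual preparation of 4-alkoxy-6-methyl-2-pyranones.

Step 6
Reactants: 10 4-(benzyloxy)-6-methyl-2H-pyran-2-one
Product: 11 4-(benzyloxy)-6-(bromomethyl)-2H-pyran-2-one
Conditions: NBS (1.0 equiv), AIBN (cat.), PhCF3, reflux, stopped before full conversion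
Reagents that add atoms: N-bromosuccinimide, O=C1CCC(=O)N1Br
Why: Wohl–Ziegler bromination as in step 2; the benzyl CH2 hangs on a vinylogous-ester oxygen and is polarity-mismatched with the electrophilic bromine atom much as in benzyl esters, which tolerate such brominations, so one equivalent of NBS taken to partial conversion should functionalise the ring methyl group, and this cheap side-branch step tolerates a modest return.

Step 7
Reactants: 8 ring C–F diol; 11 4-(benzyloxy)-6-(bromomethyl)-2H-pyran-2-one (2.2 equiv)
Product: 12 6,6'-{[2-(4-chloro-3,5-dimethoxyphenoxy)-5-methoxy-1,3-phenylene]bis(oxymethylene)}bis[4-(benzyloxy)-2H-pyran-2-one]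
Conditions: K2CO3, DMF, rt
Reagents that add atoms: none
Why: Double Williamson ether synthesis on the two equivalent phenols of 8 with a primary bromide in a polar aprotic solvent, which favours O- over C-alkylation of the electron-rich ring.

Step 8
Reactants: 12 bis(pyranonylmethyl) ether of 8
Product: 14 2,2'-{[2-(4-chloro-3,5-dimethoxyphenoxy)-5-methoxy-1,3-phenylene]bis(oxy)}bis[5-(benzyloxy)benzene-1,3-diol] (B–C(F)–D tetraol), via ring-opened bis(benzyl ester) 13 (not isolated)
Conditions: NaOBn (1.0 M in BnOH, 8 equiv), 80 → 120 °C, Ar; then 1 M HCl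
Reagents that add atoms: sodium benzyloxide, [Na+].[O-]Cc1ccccc1 (ester benzyloxy groups of 13 only, lost again on ring closure)
Why: The pyranone-to-resorcinol isomerisation of step 4 (lactone opening, intramolecular Claisen condensation, aromatisation) is run on both arms at once, and benzyloxide in benzyl alcohol is used so that ester exchange and addition–elimination at C-4 can only return a benzyl group, which keeps the two oxygens meant for rings A and E distinguishable from all others.

Step 9
Reactants: 14 B–C(F)–D tetraol
Product: 15 2,2'-{[2-(4-chloro-3,5-dimethoxyphenoxy)-5-methoxy-1,3-phenylene]bis(oxy)}bis[5-(benzyloxy)-4-bromobenzene-1,3-diol]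
Conditions: NBS (2.0 equiv, slow addition), THF, −78 → −30 °C
Reagents that add atoms: N-bromosuccinimide, O=C1CCC(=O)N1Br
Why: Electrophilic aromatic bromination: rings B and D are the only rings with free phenols and therefore by far the most nucleophilic, their two open positions are equivalent by the local symmetry of each ring, and the first bromine damps its own ring, so two equivalents of NBS at low temperature should place one bromine on each ring between OH and OBn.

Step 10
Reactants: 15 dibromo tetraol
Product: 16 dibromide core 1,3-bis[4-(benzyloxy)-3-bromo-2,6-dimethoxyphenoxy]-2-(4-chloro-3,5-dimethoxyphenoxy)-5-methoxybenzene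
Conditions: MeI (excess), K2CO3, DMF, rt → 40 °C
Reagents that add atoms: iodomethane, CI
Why: Fourfold Williamson O-methylation with a small electrophile copes with the flanked phenols and leaves aryl bromide, aryl chloride and benzyl ethers untouched.

Step 11
Reactants: 16 dibromide core; 17 (2,4,6-trimethoxyphenyl)boronic acid (5 equiv, in portions)
Product: 18 1,3-bis{[6-(benzyloxy)-2,2',4,4',6'-pentamethoxybiphenyl-3-yl]oxy}-2-(4-chloro-3,5-dimethoxyphenoxy)-5-methoxybenzene (G–B–C(F)–D–H core as dibenzyl ether)
Conditions: Pd2(dba)3 (5 mol%), SPhos (20 mol%), K3PO4·H2O (finely ground, 8 equiv), toluene, 100 °C, Ar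
Reagents that add atoms: none
Why: Suzuki–Miyaura cross-coupling: SPhos-ligated zerovalent palladium inserts into each C–Br bond, the boronate formed from 17 and phosphate hands over its aryl group, and reductive elimination from the crowded diarylpalladium species gives the biaryl, the closest known reaction type being the coupling of di-ortho-substituted aryl bromides with 2,6-dialkoxyarylboronic acids under dialkylbiarylphosphine ligands. No ring is closed and no stereocentre or stable axis arises, because rings G and H are symmetric about the new bonds. The two reacting carbons are exchanged by the mirror plane of 16, so one set of conditions serves both and two skeletal bonds are made in one operation. The step needs C–Br over C–Cl selectivity, which rests on the weaker C–Br bond and on the ring F chloride being buried between two methoxy groups on an electron-rich ring, and heating is ended as soon as aryl bromide is consumed. It also needs coupling to outrun protodeboronation of 17, hence a nearly anhydrous hydrocarbon medium, solid phosphate and portionwise addition of the boronic acid. An acetate-free palladium source is chosen so that no carboxylate is present to assist C–H palladation of the neighbouring benzyl ring, which would divert the arylpalladium species into a benzochromene.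

Step 12
Reactants: 18 hexaaryl dibenzyl ether
Product: 19 1,3-bis[(6-hydroxy-2,2',4,4',6'-pentamethoxybiphenyl-3-yl)oxy]-2-(4-chloro-3,5-dimethoxyphenoxy)-5-methoxybenzene (hexaaryl diol)
Conditions: BCl3 (6 equiv), pentamethylbenzene (15 equiv), CH2Cl2, −78 °C; then MeOH/H2O
Reagents that add atoms: none
Why: Lewis-acid debenzylation with BCl3 and pentamethylbenzene as non-basic benzyl-cation trap works at −78 °C, where aryl methyl ethers and diaryl ethers persist and C-benzylation of the electron-rich rings is intercepted, and it avoids hydrogenolysis conditions that could reduce the C–Cl bond.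

Step 13
Reactants: 19 hexaaryl diol; 5 6-(bromomethyl)-4-methoxy-2H-pyran-2-one (2.5 equiv)
Product: 20 bis[(4-methoxy-2-oxo-2H-pyran-6-yl)methyl] ether of 19
Conditions: Cs2CO3, DMF, rt
Reagents that add atoms: none
Why: Double Williamson ether synthesis: SN2 at a primary carbon lets the phenol oxygen next to the bulky ring G (or H) be substituted where a direct coupling with a 2,6-dioxygenated aryl halide would be hindered on both partners.

Step 14
Reactants: 20 bis(pyranonylmethyl) ether of 19
Product: 22 octaaryl pentadecamethyl ether with rings A and E as 2,6-dihydroxy-4-methoxyphenoxy groups, via ring-opened bis(methyl ester) 21 (not isolated)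
Conditions: NaOMe (10 equiv), MeOH/THF, sealed vessel, 65 → 120 °C, Ar; then 1 M HCl
Reagents that add atoms: sodium methoxide, [Na+].[O-]C (ester methoxy groups of 21 only, lost again on ring closure)
Why: Third use of the pyranone-to-resorcinol isomerisation (lactone opening to 21, intramolecular Claisen condensation, aromatisation), already tested in steps 4 and 8; methyl ethers, diaryl ethers, biaryl bonds and the unactivated aryl chloride are inert to methoxide.

Step 15
Reactants: 22 octaaryl pentadecamethyl ether
Product: 23 CNP0275555.0 (target)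
Conditions: BBr3 (about 3 equiv per OMe), CH2Cl2, −78 °C → rt, Ar; then ice/H2O; Sephadex LH-20 under Ar
Reagents that add atoms: none
Why: Exhaustive Lewis-acid cleavage of aryl methyl ethers with BBr3 (O-complexation, bromide attack at methyl) spares diaryl ether, biaryl and C–Cl bonds, and hydrolysis of the aryl borates releases all nineteen hydroxyl groups of 23.

Compound list
1 | 2-chloro-1,3-dimethoxybenzene | COc1cccc(OC)c1Cl | starting material
2 | 2-(4-chloro-3,5-dimethoxyphenyl)-4,4,5,5-tetramethyl-1,3,2-dioxaborolane | COc1cc(cc(OC)c1Cl)B1OC(C)(C)C(C)(C)O1 | intermediate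
3 | 4-chloro-3,5-dimethoxyphenol | COc1cc(O)cc(OC)c1Cl | intermediate
4 | 4-methoxy-6-methyl-2H-pyran-2-one | COC1=CC(=O)OC(C)=C1 | starting material
5 | 6-(bromomethyl)-4-methoxy-2H-pyran-2-one | COC1=CC(=O)OC(CBr)=C1 | intermediate
6 | 6-[(4-chloro-3,5-dimethoxyphenoxy)methyl]-4-methoxy-2H-pyran-2-one | COC1=CC(=O)OC(COc2cc(OC)c(Cl)c(OC)c2)=C1 | intermediate
7 | methyl (2E)-6-(4-chloro-3,5-dimethoxyphenoxy)-3-methoxy-5-oxohex-2-enoate | COC(=O)/C=C(/OC)CC(=O)COc1cc(OC)c(Cl)c(OC)c1 | intermediate
8 | 2-(4-chloro-3,5-dimethoxyphenoxy)-5-methoxybenzene-1,3-diol | COc1cc(O)c(Oc2cc(OC)c(Cl)c(OC)c2)c(O)c1 | intermediate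
9 | 4-hydroxy-6-methyl-2H-pyran-2-one | CC1=CC(O)=CC(=O)O1 | starting material
10 | 4-(benzyloxy)-6-methyl-2H-pyran-2-one | CC1=CC(OCc2ccccc2)=CC(=O)O1 | intermediate
11 | 4-(benzyloxy)-6-(bromomethyl)-2H-pyran-2-one | BrCC1=CC(OCc2ccccc2)=CC(=O)O1 | intermediate
12 | bis{[4-(benzyloxy)-2-oxo-2H-pyran-6-yl]methyl} ether of 8 | COc1cc(OCC2=CC(OCc3ccccc3)=CC(=O)O2)c(Oc2cc(OC)c(Cl)c(OC)c2)c(OCC2=CC(OCc3ccccc3)=CC(=O)O2)c1 | intermediate
13 | ring-opened form of 12, both arms as benzyl (2E)-3-(benzyloxy)-5-oxohex-2-enoates linked through C-6 to the ring C oxygens | COc1cc(OCC(=O)C/C(OCc2ccccc2)=C\C(=O)OCc2ccccc2)c(Oc2cc(OC)c(Cl)c(OC)c2)c(OCC(=O)C/C(OCc2ccccc2)=C\C(=O)OCc2ccccc2)c1 | intermediate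
14 | B–C(F)–D tetraol, rings B and D as 4-(benzyloxy)-2,6-dihydroxyphenoxy groups | COc1cc(Oc2c(O)cc(OCc3ccccc3)cc2O)c(Oc2cc(OC)c(Cl)c(OC)c2)c(Oc2c(O)cc(OCc3ccccc3)cc2O)c1 | intermediate
15 | dibromo tetraol, rings B and D as 4-(benzyloxy)-3-bromo-2,6-dihydroxyphenoxy groups | COc1cc(Oc2c(O)cc(OCc3ccccc3)c(Br)c2O)c(Oc2cc(OC)c(Cl)c(OC)c2)c(Oc2c(O)cc(OCc3ccccc3)c(Br)c2O)c1 | intermediate
16 | 1,3-bis[4-(benzyloxy)-3-bromo-2,6-dimethoxyphenoxy]-2-(4-chloro-3,5-dimethoxyphenoxy)-5-methoxybenzene | Brc1c(OCc2ccccc2)cc(OC)c(Oc2cc(OC)cc(Oc3c(OC)cc(OCc4ccccc4)c(Br)c3OC)c2Oc2cc(OC)c(Cl)c(OC)c2)c1OC | intermediate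
17 | (2,4,6-trimethoxyphenyl)boronic acid | COc1cc(OC)c(B(O)O)c(OC)c1 | starting material
18 | G–B–C(F)–D–H hexaaryl core as dibenzyl ether | COc1cc(OC)cc(OC)c1-c1c(OCc2ccccc2)cc(OC)c(Oc2cc(OC)cc(Oc3c(OC)cc(OCc4ccccc4)c(-c4c(OC)cc(OC)cc4OC)c3OC)c2Oc2cc(OC)c(Cl)c(OC)c2)c1OC | intermediate
19 | hexaaryl diol (free OH at C-1 of rings B and D) | COc1cc(OC)cc(OC)c1-c1c(O)cc(OC)c(Oc2cc(OC)cc(Oc3c(OC)cc(O)c(-c4c(OC)cc(OC)cc4OC)c3OC)c2Oc2cc(OC)c(Cl)c(OC)c2)c1OC | intermediate
20 | bis[(4-methoxy-2-oxo-2H-pyran-6-yl)methyl] ether of 19 | COc1cc(OC)cc(OC)c1-c1c(OCC2=CC(OC)=CC(=O)O2)cc(OC)c(Oc2cc(OC)cc(Oc3c(OC)cc(OCC4=CC(OC)=CC(=O)O4)c(-c4c(OC)cc(OC)cc4OC)c3OC)c2Oc2cc(OC)c(Cl)c(OC)c2)c1OC | intermediate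
21 | ring-opened form of 20, both arms as methyl (2E)-3-methoxy-5-oxohex-2-enoates linked through C-6 to the ring B and D oxygens | COc1cc(OC)cc(OC)c1-c1c(OCC(=O)C/C(OC)=C\C(=O)OC)cc(OC)c(Oc2cc(OC)cc(Oc3c(OC)cc(OCC(=O)C/C(OC)=C\C(=O)OC)c(-c4c(OC)cc(OC)cc4OC)c3OC)c2Oc2cc(OC)c(Cl)c(OC)c2)c1OC | intermediate
22 | octaaryl pentadecamethyl ether, rings A and E as 2,6-dihydroxy-4-methoxyphenoxy groups | COc1cc(OC)cc(OC)c1-c1c(Oc2c(O)cc(OC)cc2O)cc(OC)c(Oc2cc(OC)cc(Oc3c(OC)cc(Oc4c(O)cc(OC)cc4O)c(-c4c(OC)cc(OC)cc4OC)c3OC)c2Oc2cc(OC)c(Cl)c(OC)c2)c1OC | intermediate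
23 | CNP0275555.0 | Oc1cc(O)c(Oc2cc(O)c(Oc3cc(O)cc(Oc4c(O)cc(Oc5c(O)cc(O)cc5O)c(-c5c(O)cc(O)cc5O)c4O)c3Oc3cc(O)c(Cl)c(O)c3)c(O)c2-c2c(O)cc(O)cc2O)c(O)c1 | target

Total step count: 15. Longest linear sequence: 12 (steps 1, 3, 4, 7, 8, 9, 10, 11, 12, 13, 14, 15).

Steps most likely to fail

Step 11.
- What may go wrong: protodeboronation of the electron-rich boronic acid and hydrodebromination of the stalled arylpalladium species may outrun transmetalation at the doubly flanked carbon. Prolonged heating may also begin to engage the ring F C–Cl bond.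
- Fallback (Negishi coupling in place of boron chemistry): it sets out from 16. 1,3,5-Trimethoxybenzene is lithiated between two methoxy groups (n-BuLi, THF, 0 °C) to 2,4,6-trimethoxyphenyllithium F1. ZnCl2 converts this into (2,4,6-trimethoxyphenyl)zinc chloride F2, which is coupled with 16 under Pd2(dba)3/RuPhos in THF at 60–70 °C.
- Why it should help: the arylzinc needs neither base nor water, so the loss of nucleophile by protonolysis is removed, and this reaction type is established for tetra-ortho-substituted biaryls. The sequence comes back to the route at 18.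

Step 14.
- What may go wrong: the reaction may stall at the opened chain, or the chain may fragment by retro-Claisen cleavage before the crowded ArO–CH2 carbon closes onto the ester. Poor solubility of the large substrate in the alcoholic medium adds to the difficulty.
- Fallback (direct aryl–oxygen coupling instead of ring construction): it sets out from 19 and bypasses 20. A double Ullmann-type coupling with purchased 2-iodo-1,3,5-trimethoxybenzene (CuI, picolinic acid, K3PO4, DMSO, 100 °C, conditions under which the aryl chloride is inert) should give the permethyl (nonadecamethyl) ether F3. Exhaustive BBr3 cleavage of F3 as in step 15 comes back to the route at 23.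

Step 15.
- What may go wrong: ether cleavage may be incomplete across fifteen sites, and the free polyphenol may be lost to oxidation during isolation.
- Fallback (isolation through a stable derivative): it sets out from 22. The crude BBr3 product is not purified but acetylated at once (Ac2O, pyridine, DMAP) to the nonadecaacetate F4. F4 can be chromatographed on silica and separated from under-cleaved material.
- Return to the route: Zemplén transesterification (NaOMe cat., MeOH, Ar, then acidic resin) releases the polyphenol and comes back to the route at 23.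

Further compounds
F1 | step 11 | 2,4,6-trimethoxyphenyllithium | COc1cc(OC)c([Li])c(OC)c1
F2 | step 11 | (2,4,6-trimethoxyphenyl)zinc chloride | COc1cc(OC)c([Zn]Cl)c(OC)c1
F3 | step 14 | permethyl (nonadecamethyl) ether of 23 | COc1cc(OC)cc(OC)c1-c1c(Oc2c(OC)cc(OC)cc2OC)cc(OC)c(Oc2cc(OC)cc(Oc3c(OC)cc(Oc4c(OC)cc(OC)cc4OC)c(-c4c(OC)cc(OC)cc4OC)c3OC)c2Oc2cc(OC)c(Cl)c(OC)c2)c1OC
F4 | step 15 | nonadecaacetate of 23 | CC(=O)Oc1cc(OC(C)=O)c(Oc2cc(OC(C)=O)c(Oc3cc(OC(C)=O)cc(Oc4c(OC(C)=O)cc(Oc5c(OC(C)=O)cc(OC(C)=O)cc5OC(C)=O)c(-c5c(OC(C)=O)cc(OC(C)=O)cc5OC(C)=O)c4OC(C)=O)c3Oc3cc(OC(C)=O)c(Cl)c(OC(C)=O)c3)c(OC(C)=O)c2-c2c(OC(C)=O)cc(OC(C)=O)cc2OC(C)=O)c(OC(C)=O)c1
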